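## Retrosynthetic overview

1. Ester C–O bond: Gentiside C ⇒ (S)-1-bromo-14-methylhexadecane + 2,3-dihydroxybenzoic acid (bicarbonate-mediated carboxylate alkylation, no protecting groups).
2. Key C12–C13 bond: the bromide ⇒ 1,12-dibromododecane (electrophile, in excess) + the carbonyl carbon of (S)-2-methylbutanal used with inverted polarity, as the azo anion of its N-trityl hydrazone. This acyl-anion-type nucleophile is traceless: N2 and trityl leave after C–C bond formation, so the former C=O carbon ends as CH2.
3. (S)-2-Methylbutanal ⇒ (S)-2-methylbutan-1-ol (chiral pool). It supplies C13–C16, the C14 methyl and the only stereocentre, which is bought and never made or broken.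
4. Rings: none is formed; the only ring (the catechol arene) is bought in the acid.

Assumption: tritylhydrazine is bought as its hydrochloride and free-based (aq NaHCO3/CH2Cl2) just before use.

## Route

Step 1
Reactants: 1 (S)-2-methylbutan-1-ol
Product: 3 (S)-2-methylbutanal N-tritylhydrazone, via (S)-2-methylbutanal 2 (not isolated)
Conditions: TEMPO (1 mol %), KBr (10 mol %), NaOCl (1.1 equiv), aq NaHCO3 (pH 9.5), CH2Cl2/H2O, 0 °C, 20 min; organic layer washed (aq Na2S2O3), dried (MgSO4), then TrNHNH2 (0.95 equiv), 4 Å MS, 0 °C → rt, 3 h
Reagents that add atoms: tritylhydrazine, NNC(c1ccccc1)(c1ccccc1)c1ccccc1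
Why: Anelli TEMPO/hypochlorite oxidation stops at the aldehyde and is mild enough (0 °C, pH 9.5) to leave the α-stereocentre intact, and trapping the volatile, epimerisable aldehyde directly in the dried organic layer by neutral hydrazone condensation avoids its isolation; no new stereocentre is made (the C=N bond forms as the E isomer).

Step 2
Reactants: 3 (S)-2-methylbutanal N-tritylhydrazone; 4 1,12-dibromododecane
Product: 7 (S)-1-bromo-14-methylhexadecane, via lithium azo anion 5 (not isolated), via trityl azoalkane 6 (not isolated)
Conditions: LDA (1.05 equiv), THF, −78 °C, 30 min; 4 (4 equiv), DMPU (2 equiv), −78 → 0 °C, 3 h; EtSH (10 equiv), 0 °C → rt, 12 h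
Reagents that add atoms: none
Why: Baldwin-type azo-anion reductive alkylation: N-deprotonation gives an aza-allyl (azo) anion that the bulky trityl group directs to react at carbon, so the former aldehyde carbon acts as a traceless acyl-anion/alkyl-carbanion equivalent in an SN2 reaction with one end of the excess dibromide; the alkyl trityl diazene then loses N2 homolytically near room temperature and the secondary radical is capped by H-atom transfer from the thiol, while the C14 stereocentre is never deprotonated or ionised and is retained (the transient C13 centre forms as an epimer mixture and is erased).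

Step 3
Reactants: 7 (S)-1-bromo-14-methylhexadecane; 8 2,3-dihydroxybenzoic acid
Product: 10 Gentiside C, via potassium 2,3-dihydroxybenzoate 9 (not isolated)
Conditions: 8 (1.5 equiv), KHCO3 (1.5 equiv), NaI (10 mol %), degassed DMF, 60 °C, 16 h, N2
Reagents that add atoms: none
Why: Chemoselective SN2 O-alkylation of a carboxylate: bicarbonate deprotonates only the carboxylic acid (pKa about 3) and not the catechol hydroxyls (pKa about 10 and 13), so the primary bromide alkylates the carboxylate alone and no stereocentre is touched.

## Compound list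

1 | (S)-2-methylbutan-1-ol | CC[C@H](C)CO | starting material
2 | (S)-2-methylbutanal | CC[C@H](C)C=O | intermediate (not isolated)
3 | (E)-1-[(2S)-2-methylbutylidene]-2-tritylhydrazine [(S)-2-methylbutanal N-tritylhydrazone] | CC[C@H](C)/C=N/NC(c1ccccc1)(c1ccccc1)c1ccccc1 | intermediate
4 | 1,12-dibromododecane | BrCCCCCCCCCCCCBr | starting material
5 | lithium (E)-2-[(2S)-2-methylbutylidene]-1-tritylhydrazin-1-ide (lithium azo anion) | CC[C@H](C)/C=N/[N-]C(c1ccccc1)(c1ccccc1)c1ccccc1.[Li+] | intermediate (not isolated)
6 | (E)-1-[(14S)-1-bromo-14-methylhexadecan-13-yl]-2-trityldiazene (trityl azoalkane; mixture of C13 epimers) | CC[C@H](C)C(CCCCCCCCCCCCBr)/N=N/C(c1ccccc1)(c1ccccc1)c1ccccc1 | intermediate (not isolated)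
7 | (S)-1-bromo-14-methylhexadecane | CC[C@H](C)CCCCCCCCCCCCCBr | intermediate
8 | 2,3-dihydroxybenzoic acid | OC(=O)c1cccc(O)c1O | starting material
9 | potassium 2,3-dihydroxybenzoate | [K+].[O-]C(=O)c1cccc(O)c1O | intermediate (not isolated)
10 | Gentiside C, (S)-14-methylhexadecyl 2,3-dihydroxybenzoate | CC[C@H](C)CCCCCCCCCCCCCOC(=O)c1cccc(O)c1O | target

## Step count and risks

Total step count: 3. Longest linear sequence: 3 (1 → 3 → 7 → 10).

The route has three steps; they are ranked here from most to least likely to fail.

Step 2 (highest risk). The carbon of azo anion 5 is hindered by the adjacent sec-butyl branch, so the SN2 step may be slow or go partly at nitrogen. The dibromide can be alkylated at both ends. The radical formed on N2 loss can recombine with trityl or disproportionate instead of taking hydrogen from the thiol. Fallback, setting out from aldehyde 2 and coming back at target 10: the dried CH2Cl2 solution of 2 from step 1 is treated with propane-1,3-dithiol and BF3·OEt2 at −20 °C to give 2-[(2S)-butan-2-yl]-1,3-dithiane F1. This classical acyl-anion equivalent is lithiated (n-BuLi, THF, −20 °C) and alkylated with excess 4 (DMPU) to give 2-(12-bromododecyl)-2-[(2S)-butan-2-yl]-1,3-dithiane F2. Its bromide end alkylates 8 under the step 3 conditions to give 12-{2-[(2S)-butan-2-yl]-1,3-dithian-2-yl}dodecyl 2,3-dihydroxybenzoate F3. Raney nickel (W-2, EtOH, reflux) then removes the sulfur and gives 10; desulfurisation is placed after the esterification so that no C–Br bond meets Raney nickel.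

Step 1. Aldehyde 2 is volatile and can epimerise by enolisation during oxidation or condensation, and residual hypochlorite would destroy the hydrazine. Fallback, setting out from 1 and coming back at 7: the roles of the fragments are swapped so that the stereocentre sits one carbon away from the reacting centre of an SN2 electrophile. Alcohol 1 is converted (PPh3, I2, imidazole, CH2Cl2) into (S)-1-iodo-2-methylbutane F4. Commercial oxacyclotridecan-2-one is half-reduced (DIBAL-H, CH2Cl2, −78 °C) to 12-hydroxydodecanal F5, which is condensed with tritylhydrazine to (E)-12-hydroxydodecanal N-tritylhydrazone F6. Double deprotonation (LDA, 2.1 equiv, THF, −78 °C), C-alkylation with F4 and thiol-mediated N2 loss as in step 2 give (S)-14-methylhexadecan-1-ol F7. CBr4/PPh3 (CH2Cl2, 0 °C) converts it into 7.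

Step 3. The catechol oxygens may be alkylated in competition, the catechol can air-oxidise under basic conditions, and the intramolecularly hydrogen-bonded carboxylate may react slowly. Fallback, setting out from 8 and coming back at 10: chemoselectivity is replaced by protection. Acid 8 with BnBr/K2CO3 (DMF, 60 °C) gives benzyl 2,3-bis(benzyloxy)benzoate F8. LiOH (THF/MeOH/H2O) gives 2,3-bis(benzyloxy)benzoic acid F9. With Cs2CO3 in DMF at 50 °C it is alkylated by 7 to give (S)-14-methylhexadecyl 2,3-bis(benzyloxy)benzoate F10. Hydrogenolysis (H2, Pd/C, EtOAc, rt) gives 10.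

## Further compounds

F1 | step 2 | 2-[(2S)-butan-2-yl]-1,3-dithiane | CC[C@H](C)C1SCCCS1
F2 | step 2 | 2-(12-bromododecyl)-2-[(2S)-butan-2-yl]-1,3-dithiane | CC[C@H](C)C1(CCCCCCCCCCCCBr)SCCCS1
F3 | step 2 | 12-{2-[(2S)-butan-2-yl]-1,3-dithian-2-yl}dodecyl 2,3-dihydroxybenzoate | CC[C@H](C)C1(CCCCCCCCCCCCOC(=O)c2cccc(O)c2O)SCCCS1
F4 | step 1 | (S)-1-iodo-2-methylbutane | CC[C@H](C)CI
F5 | step 1 | 12-hydroxydodecanal | O=CCCCCCCCCCCCO
F6 | step 1 | (E)-12-hydroxydodecanal N-tritylhydrazone | OCCCCCCCCCCC/C=N/NC(c1ccccc1)(c1ccccc1)c1ccccc1
F7 | step 1 | (S)-14-methylhexadecan-1-ol | CC[C@H](C)CCCCCCCCCCCCCO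
F8 | step 3 | benzyl 2,3-bis(benzyloxy)benzoate | O=C(OCc1ccccc1)c1cccc(OCc2ccccc2)c1OCc1ccccc1
F9 | step 3 | 2,3-bis(benzyloxy)benzoic acid | OC(=O)c1cccc(OCc2ccccc2)c1OCc1ccccc1
F10 | step 3 | (S)-14-methylhexadecyl 2,3-bis(benzyloxy)benzoate | CC[C@H](C)CCCCCCCCCCCCCOC(=O)c1cccc(OCc2ccccc2)c1OCc1ccccc1
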